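The same starting material cannot stand in two places, so the open intermediate at 6.0 h is what the charge leaves once the other holders are counted. That mass balance needs few readings, and the next run hangs on it: how much partner to charge, and whether to tighten the portions.

in all of them: starting material 0.16 M (in portions, 3)
- Thursday's: partner 0.18 equiv; protic impurity 0.032 M; run made earlier; portions every 1.5 h
- Tuesday's: partner 0.86 equiv; protic impurity 0.032 M; run made earlier; portions every 1.5 h
- south: partner 1.00 equiv; protic impurity 0.0320 M; the portions of starting material follow each other after 0.40 h, the first at the start; time 6.0 h
- west: partner 0.330 equiv; protic impurity 0.0320 M; the portions of starting material follow each other after 0.40 h, the first at the start; time 6.0 h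
- south-west: partner 0.330 equiv; protic impurity 0.0320 M; the portions of starting material follow each other after 1.5 h, the first at the start; time 6.0 h
- south-east: partner 1.00 equiv; protic impurity 0.0320 M; the portions of starting material follow each other after 1.5 h, the first at the start; time 6.0 h

| run | time / h | open intermediate / % | target / % | starting material / % |
|---|---|---|---|---|
| Thursday's | 0.833 | 9 | 4 | 15 |
| Thursday's | 2.00 | 19 | 15 | 24 |
| Thursday's | 4.00 | 47 | 13 | 19 |
| Thursday's | 6.00 | 61 | 17 | 5 |
| Tuesday's | 1.50 | 3 | 15 | 8 |
| Tuesday's | 3.00 | 8 | 32 | 14 |
| Tuesday's | 5.00 | 25 | 43 | 12 |
| Tuesday's | 6.00 | 29 | 45 | 5 |

(standard deviation of a reading: 1.5 percentage points)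

1. all flasks from highest to lowest amount of open intermediate, in percent of the starting material charged, at 6.0 h (south / west / south-west / south-east)
2. the amount of open intermediate, in percent of the starting material charged of the flask you put first, at 6.0 h
3. the amount of open intermediate, in percent of the starting material charged of the flask you put last, at 6.0 h

- percentages count the starting material that a species holds: one idle adduct counts as two
- target is meant together with its crystals and idle adduct
- solid, in amounts per volume of the solution: crystals
- on the list of suspects stand: starting material -> open intermediate; partner -> second intermediate; open intermediate + second intermediate -> target; 2 second intermediate -> homo product; crystals <-> target; starting material + target <-> idle adduct; starting material + protic impurity -> quenched substrate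
- in an amount of target, one idle adduct counts as one target

At the last reading, open intermediate, target and starting material leave a gap of 17.0 % in Thursday's run and 21.0 % in Tuesday's. Protic impurity is charged at 20.0 % of the starting material in both runs, and the new flasks hold the same amount. Partner, however, stands at 0.18 equiv in Thursday's run and 0.86 equiv in Tuesday's. Replacing the two gaps by their mean gives the pool B, the share of the charge that ends as open intermediate, target or starting material: B = 81.0 %. The error of that step is half the difference, 2 percentage points, against a scatter of 1.5 points per reading.

Then open intermediate is B less end starting material less target. For target, this reckoning scales each run by its partner and takes 5 % of starting material from the slow portions. South-west, scaled from Thursday's run, gets 31.2 % of target and so 44.8 % of open intermediate. South-east, scaled from Tuesday's run, gets 52.3 % and so 23.7 %. Between these two flasks, which share their portions every 1.5 h, the partner charge moves the reckoned open intermediate by 21 points, so the next run for open intermediate is charged at 0.330 equiv. Both earlier runs had portions every 1.5 h, so this reckoning gives no figure for the tighter interval.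

The forecast gives west > south-west > south-east > south, with 50 % first and 19 % last, and holds that “West versus south-west is nearly a tie”. Its south-west of 48 % and south-east of 27 % stand against the 44.8 % and 23.7 % reckoned here.

    starting material → open intermediate (k = 0.0110 min⁻¹)
    partner → second intermediate (k = 0.0880 min⁻¹)
    open intermediate + second intermediate → target (k = 0.570 L mol⁻¹ min⁻¹)
    2 second intermediate → homo product (k = 0.0390 L mol⁻¹ min⁻¹)
    crystals ⇌ target, rate k5*(cs5 - [target]) while solid is left; crystals form when [target] > cs5 (solubility = 0.0650 M, k = 0.630 min⁻¹)
    starting material + target ⇌ idle adduct, settled at all times (K = 7.40 L mol⁻¹)
    starting material + protic impurity → quenched substrate (k = 0.120 L mol⁻¹ min⁻¹)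

The flasks give west > south-west > south-east > south, from 53.0 % in west down to 21.2 % in south, the order of the forecast. In south, quenched substrate stands at 15.1 %, with protic impurity at 25 % of its own charge. B less south's 3.25 % of starting material and 58.9 % of target leaves 18.9 %, against the 21.2 %. The same flask at 0.400 equiv of partner holds 2.76 % of starting material and 33.1 % of target, so B leaves 45.1 %, and that flask gives 48.0 %.

(All runs were generated by integration with made-up constants.)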